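**Retrosynthetic overview**
- The 3'–8'' biaryl bond is cut last: a base-free Negishi union of 3'-iodosakuranetin with the zinc reagent of 5-hydroxy-8-iodo-7-methoxy-2-(4-methoxyphenyl)chromen-4-one, all phenols masked transiently as silyl ethers.
- The flavanone half, with both of its rings and the only stereocentre, is (2S)-naringenin after 7-O-methylation and iodination ortho to the 4'-phenol.
- The flavone half: ring A iodination and 5-O-demethylation follow construction of pyranone ring C from an isoxazole (N–O reduction, then closure of the unmasked phenol onto the β-amino enone with loss of ammonia).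
- Key step: that isoxazole comes from a thermal [3+2] cycloaddition of 4-methoxybenzonitrile oxide to 2-ethynyl-1,5-dimethoxy-3-(methoxymethoxy)benzene; the new ring already carries C2, C3, C4 and the carbonyl oxygen of the future pyranone.
- Ring order: isoxazole (cycloaddition), then flavone ring C (ring transposition), then the biaryl union; the chromanone and all benzene rings are bought.

Assumption: commercial (2S)-naringenin is the single enantiomer (ee checked by chiral HPLC), and the two rotamers about the biaryl bond interconvert at room temperature, so C2 is the only stereo-element to control.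

Step 1
Reactants: 1 (2S)-naringenin [(2S)-5,7-dihydroxy-2-(4-hydroxyphenyl)chroman-4-one]
Product: 2 (2S)-sakuranetin [(2S)-5-hydroxy-2-(4-hydroxyphenyl)-7-methoxychroman-4-one]
Conditions: TMSCHN2 (1.05 equiv), MeOH/toluene 1:3, 0 °C to rt
Reagents that add atoms: trimethylsilyldiazomethane, C[Si](C)(C)C=[N+]=[N-]
Why: Diazoalkane O-methylation follows phenol acidity, so the 7-OH (para to the carbonyl, the most acidic) is methylated before the 4'-OH while the hydrogen-bonded 5-OH does not react, and these base-free conditions cannot epimerise C2, whose (S) configuration is the one bought in naringenin.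

Step 2
Reactants: 2 (2S)-sakuranetin
Product: 3 (2S)-3'-iodosakuranetin [(2S)-5-hydroxy-2-(4-hydroxy-3-iodophenyl)-7-methoxychroman-4-one]
Conditions: I2 (1.0 equiv), NaHCO3 (2.5 equiv), THF/H2O 1:1, 0 °C, 1 h; Na2S2O3, then pH 5
Reagents that add atoms: iodine, [I][I]
Why: Electrophilic aromatic iodination through the phenoxide: in cold bicarbonate only the 4'-OH is appreciably ionised (the 5-OH is chelated, the 7-oxygen is capped), so iodine enters ring B ortho to the 4'-oxygen, and the weak base, low temperature and short time keep base-induced opening of the pyranone (the racemisation pathway) negligible.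

Step 3
Reactants: 4 2-hydroxy-4,6-dimethoxybenzaldehyde
Product: 5 2,4-dimethoxy-6-(methoxymethoxy)benzaldehyde
Conditions: MOMCl (1.3 equiv), K2CO3 (2 equiv), acetone, rt to 50 °C
Reagents that add atoms: chloromethyl methyl ether, COCCl
Why: Williamson-type O-alkylation of the salicylaldehyde phenoxide gives a methoxymethyl acetal that survives the basic alkyne synthesis, the cycloaddition and the reduction, and is removed by the acid that closes ring C in step 6.

Step 4
Reactants: 5 2,4-dimethoxy-6-(methoxymethoxy)benzaldehyde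
Product: 6 2-ethynyl-1,5-dimethoxy-3-(methoxymethoxy)benzene
Conditions: dimethyl (1-diazo-2-oxopropyl)phosphonate (1.5 equiv), K2CO3 (2.5 equiv), MeOH, rt to 40 °C
Reagents that add atoms: dimethyl (1-diazo-2-oxopropyl)phosphonate, CC(=O)C(=[N+]=[N-])P(=O)(OC)OC
Why: Seyferth–Gilbert homologation in its Ohira–Bestmann form: methanolysis of the reagent gives the diazomethylphosphonate anion, Horner–Wadsworth–Emmons addition to the aldehyde and loss of phosphate give a diazoalkene, and loss of N2 followed by a 1,2-hydrogen shift gives the terminal alkyne.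

Step 5
Reactants: 6 2-ethynyl-1,5-dimethoxy-3-(methoxymethoxy)benzene; 7 N-hydroxy-4-methoxybenzimidoyl chloride
Product: 9 5-[2,4-dimethoxy-6-(methoxymethoxy)phenyl]-3-(4-methoxyphenyl)isoxazole, via 4-methoxybenzonitrile oxide 8 (not isolated)
Conditions: 7 (2 equiv, in portions), NaHCO3 (4 equiv), EtOAc, 50 °C
Reagents that add atoms: none
Why: Key step, a thermal Huisgen [3+2] cycloaddition: bicarbonate releases the nitrile oxide slowly (limiting its dimerisation) and it adds across the terminal alkyne in a concerted manner, carbon to the CH terminus and oxygen to the aryl-bearing carbon, giving only the 3,5-disubstituted isoxazole, a ring that already holds C2, C3, C4 and the carbonyl oxygen of the flavone.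

Step 6
Reactants: 9 5-[2,4-dimethoxy-6-(methoxymethoxy)phenyl]-3-(4-methoxyphenyl)isoxazole
Product: 12 5,7-dimethoxy-2-(4-methoxyphenyl)-4H-chromen-4-one, via MOM-protected amino enone 10 (not isolated), via hydroxyaryl amino enone 11 (not isolated)
Conditions: Mo(CO)6 (1.2 equiv), MeCN/H2O 10:1, 80 °C; filter, concentrate; 3 M HCl in MeOH, 60 °C
Reagents that add atoms: none
Why: Reductive N–O cleavage of the isoxazole by zerovalent molybdenum gives the (Z)-β-amino enone, acid then removes the acetal, and the freed phenol adds to the β-carbon and expels ammonia (conjugate addition–elimination), which transposes the cycloaddition-made ring into pyranone ring C.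

Step 7
Reactants: 12 5,7-dimethoxy-2-(4-methoxyphenyl)-4H-chromen-4-one
Product: 13 8-iodo-5,7-dimethoxy-2-(4-methoxyphenyl)-4H-chromen-4-one
Conditions: NIS (1.1 equiv), TFA (0.3 equiv), MeCN, rt
Reagents that add atoms: N-iodosuccinimide, O=C1CCC(=O)N1I
Why: Electrophilic aromatic iodination of the dimethoxylated ring A: with the 5-oxygen alkylated, attack goes to C8 (ortho to the 7-methoxy group, para to the 5-methoxy group), while C3 and the anisyl ring are deactivated by conjugation to the carbonyl.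

Step 8
Reactants: 13 8-iodo-5,7-dimethoxy-2-(4-methoxyphenyl)-4H-chromen-4-one
Product: 14 5-hydroxy-8-iodo-7-methoxy-2-(4-methoxyphenyl)-4H-chromen-4-one
Conditions: BCl3 (1.5 equiv), CH2Cl2, −78 to 0 °C; then H2O
Reagents that add atoms: none
Why: Chelation-directed Lewis acid ether cleavage: BCl3 bound to the C4 carbonyl removes only the peri 5-O-methyl group, leaving the 7- and 4'-methyl ethers and the C–I bond intact, and it is done here so that the Lewis acid never meets the flavanone stereocentre.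

Step 9
Reactants: 14 5-hydroxy-8-iodo-7-methoxy-2-(4-methoxyphenyl)-4H-chromen-4-one; 3 (2S)-3'-iodosakuranetin
Product: 19 target, via silylated iodoflavone 15 (not isolated), via flavonylzinc iodide 16 (not isolated), via silylated iodoflavanone 17 (not isolated), via silylated biaryl 18 (not isolated)
Conditions: (a) 14 (1.6 equiv), HMDS, TMSCl (5 mol%), THF, 60 °C, evaporate; Zn, LiCl, THF, 50 °C; (b) 3, HMDS, TMSCl (5 mol%), THF, 60 °C, evaporate; (c) a + b, Pd(OAc)2 (4 mol%), RuPhos (8 mol%), THF/NMP 2:1, 65 °C; (d) 1 M HCl, MeOH, rt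
Reagents that add atoms: none
Why: Negishi cross-coupling: zinc inserts into the C8–I bond, zerovalent palladium formed from Pd(OAc)2 and RuPhos adds to the C3'–I bond, and transmetalation and reductive elimination forge the tri-ortho-substituted biaryl; the silyl ethers stop protonation of the zinc reagent, the absence of base leaves C2 (S) untouched, and acidic methanol removes the three silyl groups.

**Compound list**
1 | (2S)-naringenin [(2S)-5,7-dihydroxy-2-(4-hydroxyphenyl)chroman-4-one] | O=C1C[C@@H](c2ccc(O)cc2)Oc2cc(O)cc(O)c12 | starting material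
2 | (2S)-sakuranetin [(2S)-5-hydroxy-2-(4-hydroxyphenyl)-7-methoxychroman-4-one] | O=C1C[C@@H](c2ccc(O)cc2)Oc2cc(OC)cc(O)c12 | intermediate
3 | (2S)-3'-iodosakuranetin [(2S)-5-hydroxy-2-(4-hydroxy-3-iodophenyl)-7-methoxychroman-4-one] | O=C1C[C@@H](c2ccc(O)c(I)c2)Oc2cc(OC)cc(O)c12 | intermediate
4 | 2-hydroxy-4,6-dimethoxybenzaldehyde | COc1cc(O)c(C=O)c(OC)c1 | starting material
5 | 2,4-dimethoxy-6-(methoxymethoxy)benzaldehyde | COCOc1cc(OC)cc(OC)c1C=O | intermediate
6 | 2-ethynyl-1,5-dimethoxy-3-(methoxymethoxy)benzene | COCOc1cc(OC)cc(OC)c1C#C | intermediate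
7 | N-hydroxy-4-methoxybenzimidoyl chloride | COc1ccc(C(Cl)=NO)cc1 | starting material
8 | 4-methoxybenzonitrile oxide | COc1ccc(C#[N+][O-])cc1 | intermediate
9 | 5-[2,4-dimethoxy-6-(methoxymethoxy)phenyl]-3-(4-methoxyphenyl)isoxazole | COCOc1cc(OC)cc(OC)c1-c1cc(-c2ccc(OC)cc2)no1 | intermediate
10 | (Z)-3-amino-1-[2,4-dimethoxy-6-(methoxymethoxy)phenyl]-3-(4-methoxyphenyl)prop-2-en-1-one | N/C(c1ccc(OC)cc1)=C\C(=O)c1c(OC)cc(OC)cc1OCOC | intermediate
11 | (Z)-3-amino-1-(2-hydroxy-4,6-dimethoxyphenyl)-3-(4-methoxyphenyl)prop-2-en-1-one | N/C(c1ccc(OC)cc1)=C\C(=O)c1c(OC)cc(OC)cc1O | intermediate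
12 | 5,7-dimethoxy-2-(4-methoxyphenyl)-4H-chromen-4-one | COc1ccc(-c2cc(=O)c3c(OC)cc(OC)cc3o2)cc1 | intermediate
13 | 8-iodo-5,7-dimethoxy-2-(4-methoxyphenyl)-4H-chromen-4-one | COc1ccc(-c2cc(=O)c3c(OC)cc(OC)c(I)c3o2)cc1 | intermediate
14 | 5-hydroxy-8-iodo-7-methoxy-2-(4-methoxyphenyl)-4H-chromen-4-one | COc1ccc(-c2cc(=O)c3c(O)cc(OC)c(I)c3o2)cc1 | intermediate
15 | 8-iodo-7-methoxy-2-(4-methoxyphenyl)-5-(trimethylsilyloxy)-4H-chromen-4-one | COc1ccc(-c2cc(=O)c3c(O[Si](C)(C)C)cc(OC)c(I)c3o2)cc1 | intermediate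
16 | iodo[7-methoxy-2-(4-methoxyphenyl)-4-oxo-5-(trimethylsilyloxy)-4H-chromen-8-yl]zinc | COc1ccc(-c2cc(=O)c3c(O[Si](C)(C)C)cc(OC)c([Zn]I)c3o2)cc1 | intermediate
17 | (2S)-2-[3-iodo-4-(trimethylsilyloxy)phenyl]-7-methoxy-5-(trimethylsilyloxy)chroman-4-one | O=C1C[C@@H](c2ccc(O[Si](C)(C)C)c(I)c2)Oc2cc(OC)cc(O[Si](C)(C)C)c12 | intermediate
18 | (2S)-7-methoxy-2-[3-[7-methoxy-2-(4-methoxyphenyl)-4-oxo-5-(trimethylsilyloxy)-4H-chromen-8-yl]-4-(trimethylsilyloxy)phenyl]-5-(trimethylsilyloxy)chroman-4-one | O=C1C[C@@H](c2ccc(O[Si](C)(C)C)c(-c3c(OC)cc(O[Si](C)(C)C)c4c(=O)cc(-c5ccc(OC)cc5)oc34)c2)Oc2cc(OC)cc(O[Si](C)(C)C)c12 | intermediate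
19 | (2S)-5-hydroxy-2-[4-hydroxy-3-[5-hydroxy-7-methoxy-2-(4-methoxyphenyl)-4-oxo-4H-chromen-8-yl]phenyl]-7-methoxychroman-4-one | COc1ccc(-c2cc(=O)c3c(O)cc(OC)c(-c4cc([C@@H]5CC(=O)c6c(O)cc(OC)cc6O5)ccc4O)c3o2)cc1 | target

**Step count:** 9 steps in total. **Longest linear sequence:** 7 steps (steps 3 to 9, from 4).

**Steps most likely to fail**

Step 2 (site-selective iodination). Ring A of sakuranetin is also electron-rich, di-iodination can occur, and prolonged exposure of the 4'-phenoxide risks ring opening and loss of ee. The fallback makes the C3'–halogen bond through a sterically governed C–H borylation and sets out from 2. [Ir(OMe)(cod)]2/dtbpy, HBpin, THF, 60 °C, then MeOH gives (2S)-5-hydroxy-2-[4-hydroxy-3-(4,4,5,5-tetramethyl-1,3,2-dioxaborolan-2-yl)phenyl]-7-methoxychroman-4-one F1. The O-borylated phenol steers iridium to its ortho C–H, and both ring A hydrogens are flanked on two sides and do not react. CuI/1,10-phenanthroline, KI, MeOH/H2O, air, 60 °C then exchanges boron for iodine, and the route is back at 3.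

Step 7 (C8 against C6 in the iodination of the flavone). The fallback places the iodine before ring C exists, using the ortho-directing hydrogen-bonded phenol of the aldehyde, and sets out from 4. Benzyltrimethylammonium dichloroiodate, CaCO3, CH2Cl2/MeOH gives 2-hydroxy-3-iodo-4,6-dimethoxybenzaldehyde F2. The chemistry of steps 3 to 6 is then repeated on the iodinated series:
- 3-iodo-4,6-dimethoxy-2-(methoxymethoxy)benzaldehyde F3;
- 2-ethynyl-4-iodo-1,5-dimethoxy-3-(methoxymethoxy)benzene F4;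
- 5-[3-iodo-4,6-dimethoxy-2-(methoxymethoxy)phenyl]-3-(4-methoxyphenyl)isoxazole F5;
- in the Mo(CO)6 then HCl/MeOH pot, the amino enone (Z)-3-amino-1-[3-iodo-4,6-dimethoxy-2-(methoxymethoxy)phenyl]-3-(4-methoxyphenyl)prop-2-en-1-one F6 and its free phenol (Z)-3-amino-1-(2-hydroxy-3-iodo-4,6-dimethoxyphenyl)-3-(4-methoxyphenyl)prop-2-en-1-one F7.

Ring closure through the oxygen next to iodine can only give the 8-iodo isomer, so the route is rejoined at 13.

Step 9 (tri-ortho-substituted biaryl). Transmetalation is slow, and protodezincation and homocoupling compete. The fallback is a Suzuki–Miyaura union with the ring B phenol masked as an acetal and boron on the flavone; it sets out from 3 and 14.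
- MOMCl, iPr2NEt, CH2Cl2, 0 °C converts 3 into (2S)-5-hydroxy-2-[3-iodo-4-(methoxymethoxy)phenyl]-7-methoxychroman-4-one F8.
- B2pin2, KOAc, PdCl2(dppf), dioxane, 90 °C converts 14 into 5-hydroxy-7-methoxy-2-(4-methoxyphenyl)-8-(4,4,5,5-tetramethyl-1,3,2-dioxaborolan-2-yl)-4H-chromen-4-one F9.
- Pd(OAc)2/SPhos, K3PO4, THF/H2O, 40 °C joins them to (2S)-5-hydroxy-2-[3-[5-hydroxy-7-methoxy-2-(4-methoxyphenyl)-4-oxo-4H-chromen-8-yl]-4-(methoxymethoxy)phenyl]-7-methoxychroman-4-one F10. With the 4'-oxygen alkylated the flavanone cannot open through a quinone methide, so the short, mild basic exposure should be tolerated.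
- 1 M HCl in MeOH at rt removes the acetal, and the route is back at 19.

Further compounds
F1 | step 2 | (2S)-5-hydroxy-2-[4-hydroxy-3-(4,4,5,5-tetramethyl-1,3,2-dioxaborolan-2-yl)phenyl]-7-methoxychroman-4-one | O=C1C[C@@H](c2ccc(O)c(B3OC(C)(C)C(C)(C)O3)c2)Oc2cc(OC)cc(O)c12
F2 | step 7 | 2-hydroxy-3-iodo-4,6-dimethoxybenzaldehyde | COc1cc(OC)c(C=O)c(O)c1I
F3 | step 7 | 3-iodo-4,6-dimethoxy-2-(methoxymethoxy)benzaldehyde | COCOc1c(I)c(OC)cc(OC)c1C=O
F4 | step 7 | 2-ethynyl-4-iodo-1,5-dimethoxy-3-(methoxymethoxy)benzene | COCOc1c(I)c(OC)cc(OC)c1C#C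
F5 | step 7 | 5-[3-iodo-4,6-dimethoxy-2-(methoxymethoxy)phenyl]-3-(4-methoxyphenyl)isoxazole | COCOc1c(I)c(OC)cc(OC)c1-c1cc(-c2ccc(OC)cc2)no1
F6 | step 7 | (Z)-3-amino-1-[3-iodo-4,6-dimethoxy-2-(methoxymethoxy)phenyl]-3-(4-methoxyphenyl)prop-2-en-1-one | N/C(c1ccc(OC)cc1)=C\C(=O)c1c(OC)cc(OC)c(I)c1OCOC
F7 | step 7 | (Z)-3-amino-1-(2-hydroxy-3-iodo-4,6-dimethoxyphenyl)-3-(4-methoxyphenyl)prop-2-en-1-one | N/C(c1ccc(OC)cc1)=C\C(=O)c1c(OC)cc(OC)c(I)c1O
F8 | step 9 | (2S)-5-hydroxy-2-[3-iodo-4-(methoxymethoxy)phenyl]-7-methoxychroman-4-one | O=C1C[C@@H](c2ccc(OCOC)c(I)c2)Oc2cc(OC)cc(O)c12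
F9 | step 9 | 5-hydroxy-7-methoxy-2-(4-methoxyphenyl)-8-(4,4,5,5-tetramethyl-1,3,2-dioxaborolan-2-yl)-4H-chromen-4-one | COc1ccc(-c2cc(=O)c3c(O)cc(OC)c(B4OC(C)(C)C(C)(C)O4)c3o2)cc1
F10 | step 9 | (2S)-5-hydroxy-2-[3-[5-hydroxy-7-methoxy-2-(4-methoxyphenyl)-4-oxo-4H-chromen-8-yl]-4-(methoxymethoxy)phenyl]-7-methoxychroman-4-one | O=C1C[C@@H](c2ccc(OCOC)c(-c3c(OC)cc(O)c4c(=O)cc(-c5ccc(OC)cc5)oc34)c2)Oc2cc(OC)cc(O)c12
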